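**Closed vessel.** The vessel holds Z and J, stirred at constant volume, and each J that lands puts one arm on Z, giving L, then E, then X.

| flask | Z | J | remark | time |
|---|---|---|---|---|
| beta | 0.079 M | 1.3 equiv | run made earlier |  |
| eta | 0.079 M | 3 equiv | run made earlier |  |
| flask | 0.079 M | 2.00 equiv |  | 10 h |

| run | time / h | Z / % | L / % |
|---|---|---|---|
| beta | 0.833 | 12 | 60 |
| beta | 2.00 | 8 | 61 |
| beta | 4.00 | 6 | 58 |
| beta | 6.00 | 6 | 60 |
| eta | 0.500 | 3 | 29 |
| eta | 1.00 | 0 | 30 |
| eta | 2.50 | 2 | 30 |
| eta | 6.00 | 4 | 28 |

(each reading ± 1.5 percentage points)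

- the Z standing at 10 h, as a percentage of the Z charged
- the L standing at 10 h, as a percentage of the Z charged
- the E standing at 10 h, as a percentage of the Z charged
- the X standing at 10 h, as a percentage of the Z charged

**Counting arms.** The bench rule says arms per Z equal the equivalents of J charged. I count L as one arm and the unread rest as two. The last two beta readings then give 1.29 against 1.3 equiv charged. Those of eta give 1.65 against 3 equiv, so per equivalent eta lands 55.4% of what beta lands. The two arms are a guess that no reading tests, so beta's match does not show the rule holding there.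

**Dropping J.** I assume both first steps run in proportion to J, so dividing one rate by the other removes J. What remains is the selectivity factor κ, the rate constant of J on L over that of J on Z. Integrated, with z and l as fractions of the Z charged, it gives l = (z^κ − z)/(1 − κ). Beta's last readings give z = 6.00% and l = 59.0%. One pass from a trial value of a quarter gives κ = 0.263. A straight line in equivalents between beta and eta puts z at 4.76% in this flask, so my curve gives L 54.5%.

**The forecast.** It says Z 3%, L 43%, E 47%, X 7%: “I interpolate empirically”. Its L lies 12 percentage points below mine.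

**The flask.** It gives Z 2.22%, L 53.9%, E 36.8%, X 2.04%.

    Z + J → L + Q (k = 11.0 M⁻¹ min⁻¹)
    J + L → E + Q (k = 3.00 M⁻¹ min⁻¹)
    J + E → X + Q (k = 0.480 M⁻¹ min⁻¹)
    J → G (k = 0.200 min⁻¹)
    2 Z → D (k = 0.280 M⁻¹ min⁻¹)

Half the turnover of Z + J is done by 0.444 min and half that of J + L by 1.74 min, and J stands at 0% at 1.00 h. After that, Z slips from 4.73% to 2.22% by 10.0 h while D rises from 2.46% to 4.97% and L holds at 53.9%. On the Z of 1.00 h, the curve gives L 54.4%.

**Second flask.** The neighbour charged with 0.32 M of Z ends with Z at 0.341%, and on that z the curve gives L 30.0%. The computed flask holds 32.1%.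

(The runs were computed for an exercise, and the scatter is random.)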